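Count what is left. You asked for a quick number on these flasks and guessed that more Z gives more X, and I doubted that past a certain dose.

| flask | L | Z | remark | time |
|---|---|---|---|---|
| Wednesday's | 20 mM | 4.5 mM (fed, over 2.5 h) | run made earlier |  |
| Tuesday's | 20 mM | 32 mM (fed, over 2.5 h) | run made earlier |  |
| Sunday's | 20 mM | 240 mM (fed, over 2.5 h) | run made earlier |  |
| birch | 20 mM | 4.00 mM (fed, over 2.5 h) |  | 2.5 h |
| alder | 20 mM | 12.0 mM (fed, over 2.5 h) |  | 2.5 h |
| elm | 20 mM | 40.0 mM (fed, over 2.5 h) |  | 2.5 h |
| maple | 20 mM | 100 mM (fed, over 2.5 h) |  | 2.5 h |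
| cedar | 20 mM | 300 mM (fed, over 2.5 h) |  | 2.5 h |

- Wednesday's (time / h: X / %, L / %): 0.333: 0.7, 99.5; 0.833: 2.4, 100.1; 1.50: 0.8, 97.2; 2.50: 1.6, 93.7
- Tuesday's (time / h: X / %, L / %): 0.200: 0.5, 101.3; 0.500: 0, 96.4; 1.00: 2.1, 90.5; 2.50: 7.1, 61.1
- Sunday's (time / h: X / %, L / %): 0.667: 11.7, 72.8; 1.33: 18.2, 27.6; 2.00: 11.7, 5.8; 2.50: 6.3, 1.1

(standard deviation of a reading: 1 percentage point)

- "hardly changes" means that all values lie within two and a half points (for a concentration: within two and a half percent of the largest)

- amount of X at the end, in percent of the L charged for birch, alder, elm, maple, cedar, in this order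
- how the row runs (falls all the way / rises, then falls / rises all the way / hardly changes / falls, then rises)

I worked with the fraction of L left. Sunday's reading of 27.6 % at 1.33 h, with Z climbing in step with the feed, gave a rate constant of 0.0152 mM⁻¹ h⁻¹. From that I carried the end exposure, minus the logarithm of the fraction of L left at the end of an even feed, per mM of Z charged, which came to 0.0190 mM⁻¹. On Tuesday's flask it reckoned too little L left, 54.5 % against a reading of 61.1 %.

In this reckoning the rate of loss of L under an even feed tops out in time when the exponent stands at 0.5, which on Sunday's flask I put at 0.829 h. Sunday's X read higher at 1.33 h than at its other times, with equal readings either side, so I read a lag of 0.501 h. I therefore took X at the end to report the rate of loss of L at 2.00 h. Across doses at that fixed moment, dose times fraction left turns over in this reckoning where the exponent reaches one, which I put at 82.5 mM, above elm's charge and below maple's. I committed to that turn, not to heights.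

The forecast supplied the heights: 1.2 %, 3.2 %, 8.5 %, 11.5 %, 4.5 %, so rises, then falls, on the ground that “X therefore tracks the recent L consumption rate”.

The flasks gave 1.08 %, 3.00 %, 7.64 %, 10.5 %, 5.86 %, so rises, then falls, as forecast.

    J ⇌ X (K = 1.90, k = 15.0 h⁻¹)
    J ⇌ D (K = 290, k = 6.20 h⁻¹)
    L + Z → J + Q (k = 16.0 M⁻¹ h⁻¹)

In cedar the exposure put the fraction left at 0.339 %, and the flask held 0.408 % of L, the limiting reagent, at the end. Its X ended at 5.86 %, and two parts of the reason act together: the cedar run without the back reaction of X to J ended at 71.0 %, and the cedar run without the loss of J to D, both ways, at 65.2 %. Maple's exposure gave 15.0 % left, and that flask held 18.2 % of L at the end. From maple to cedar X changed by −4.6 percentage points, but without that back reaction by 14 points.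

(The earlier runs and the new flask were computed for an exercise; the scatter is artificial.)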